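**Strategy.** The decalin is disconnected at C1–C10 in ring A. In the key step a titanocene-catalysed reductive opening of a C9–C10 epoxide releases the tertiary C10 radical, which adds 6-endo to C1 of a vinyl ketone (C1=C2–C3=O): one operation closes ring A, builds the quaternary C10 with its methyl anti to H5, and installs the C3 carbonyl. It exploits the 1,4-relationship between C10 and the C3 oxygen across ring A. The precursor is an acyclic epoxy enone whose C5 stereocentre comes from an Ireland–Claisen chirality transfer; ring B is closed afterwards by a 6-exo alkenyl-radical cyclisation (C8–C9) that leaves the C7=C8 alkene. C9–C15 derive from (S)-citronellol.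

Key step: step 12

Remark: atom labels are those of the labdane skeleton of the target (ring A: C1–C5 and C10; ring B: C5–C10; C20 is the methyl on C10; side chain C11–C16 on C9); the SMILES is read as 3-hydroxyl axial (trans to the C10 methyl), C13 (S) and an (R)-2-methylbutanoate, and (Z)-3-iodobut-2-en-1-ol, (S)-citronellol and (R)-2-methylbutanoic acid are taken as purchasable.

Step 1
Reactants: 1 (Z)-3-iodobut-2-en-1-ol
Product: 2 (Z)-1-bromo-3-iodobut-2-ene
Conditions: CBr4, PPh3, CH2Cl2, 0 °C
Reagents that add atoms: tetrabromomethane, BrC(Br)(Br)Br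
Why: Appel bromination converts the primary allylic alcohol into the bromide under neutral conditions that leave the alkenyl iodide and its Z geometry untouched.

Step 2
Reactants: 2 (Z)-1-bromo-3-iodobut-2-ene
Product: 3 (Z)-2-iodohept-2-en-5-yne
Conditions: CH3C≡CMgBr, CuI (10 mol%), THF, 0 °C
Reagents that add atoms: prop-1-ynylmagnesium bromide, CC#C[Mg]Br
Why: CuI-catalysed SN2 coupling of an alkynyl Grignard reagent with a primary allylic bromide gives the skipped enyne, the alkenyl iodide being inert to the Grignard reagent at this temperature.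

Step 3
Reactants: 4 (S)-citronellol
Product: 5 tert-butyl{[(3S)-3,7-dimethyloct-6-en-1-yl]oxy}dimethylsilane
Conditions: TBSCl, imidazole, DMF, rt
Reagents that add atoms: tert-butyldimethylsilyl chloride, CC(C)(C)[Si](C)(C)Cl
Why: Silyl ether formation masks the primary alcohol (the later C15 oxygen) for the basic and organometallic steps, and the C13 stereocentre is taken unchanged from (S)-citronellol.

Step 4
Reactants: 5 tert-butyl{[(3S)-3,7-dimethyloct-6-en-1-yl]oxy}dimethylsilane
Product: 7 (4S)-6-[(tert-butyldimethylsilyl)oxy]-4-methylhexanal, via ozonide 6 (not isolated)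
Conditions: O3, CH2Cl2, −78 °C; PPh3
Reagents that add atoms: ozone, [O-][O+]=O
Why: Ozonolysis with reductive work-up cleaves the trisubstituted alkene and unveils the aldehyde carbon that becomes C9.

Step 5
Reactants: 3 (Z)-2-iodohept-2-en-5-yne; 7 (4S)-6-[(tert-butyldimethylsilyl)oxy]-4-methylhexanal
Product: 10 (3S,6R,7Z)-1-[(tert-butyldimethylsilyl)oxy]-3,7-dimethyldodec-7-en-10-yn-6-ol, via alkenyllithium 8 (not isolated), via dialkenylzinc 9 (not isolated)
Conditions: t-BuLi, Et2O, −78 °C; ZnBr2 (0.5 equiv); TEEDA, (−)-MIB (10 mol%), toluene, 0 °C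
Reagents that add atoms: none
Why: Iodine–lithium exchange with retention, transmetalation to zinc and amino-alcohol-catalysed asymmetric alkenylzinc addition to the aldehyde, in which the morpholinoisoborneol ligand (enantiomer chosen for Si-face delivery) sets the (R)-carbinol at C9 and the Z geometry of the alkenyl unit is carried over.

Step 6
Reactants: 10 (3S,6R,7Z)-1-[(tert-butyldimethylsilyl)oxy]-3,7-dimethyldodec-7-en-10-yn-6-ol
Product: 12 (3S,6R,7Z,10E)-1-[(tert-butyldimethylsilyl)oxy]-11-iodo-3,7-dimethyldodeca-7,10-dien-6-ol, via alkenylzirconocene 11 (not isolated)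
Conditions: Cp2Zr(H)Cl (2.5 equiv), THF, rt to 40 °C; I2, 0 °C
Reagents that add atoms: iodine, II
Why: Hydrozirconation adds Zr–H syn across the alkyne and, under equilibrating conditions, places zirconium on the less hindered carbon next to the methyl group, and iodinolysis with retention then gives the E-alkenyl iodide while the trisubstituted alkene stays untouched.

Step 7
Reactants: 12 (3S,6R,7Z,10E)-1-[(tert-butyldimethylsilyl)oxy]-11-iodo-3,7-dimethyldodeca-7,10-dien-6-ol
Product: 13 the 2-methylpropanoate of 12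
Conditions: (CH3)2CHCOCl, pyridine, DMAP (5 mol%), CH2Cl2, 0 °C
Reagents that add atoms: 2-methylpropanoyl chloride, CC(C)C(Cl)=O
Why: DMAP-catalysed acylation of the secondary allylic alcohol installs the ester needed for the sigmatropic step without touching any stereocentre.

Step 8
Reactants: 13 the 2-methylpropanoate of 12
Product: 16 (3R,4E,8S)-10-[(tert-butyldimethylsilyl)oxy]-3-[(2E)-3-iodobut-2-en-1-yl]-2,2,4,8-tetramethyldec-4-enoic acid, via silyl ketene acetal 14 (not isolated), via trimethylsilyl ester 15 (not isolated)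
Conditions: LiN(i-Pr)2, THF, −78 °C; Me3SiCl, Et3N; −78 to 60 °C; 1 M HCl, 0 °C
Reagents that add atoms: none
Why: Ireland–Claisen rearrangement through a chair transition state in which the C11 chain on the carbinol carbon is equatorial (the axial alternative would clash with the cis allylic substituent of the Z alkene), so that the C–O bond is exchanged suprafacially for the C4–C5 bond, which sets C5 (R) by 1,3-chirality transfer from the (R)-carbinol and gives the E C9=C10 alkene.

Step 9
Reactants: 16 (3R,4E,8S)-10-[(tert-butyldimethylsilyl)oxy]-3-[(2E)-3-iodobut-2-en-1-yl]-2,2,4,8-tetramethyldec-4-enoic acid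
Product: 18 the N-methoxy-N-methylamide of 16, via acid chloride 17 (not isolated)
Conditions: 1-chloro-N,N,2-trimethylpropenylamine, CH2Cl2, 0 °C; MeNHOMe·HCl, pyridine, 0 °C to rt
Reagents that add atoms: N,O-dimethylhydroxylamine hydrochloride, CNOC.Cl
Why: Neutral acid chloride formation with the α-chloroenamine (tolerated by the silyl ether) activates the hindered α-quaternary acid for amidation to the Weinreb amide.

Step 10
Reactants: 18 the N-methoxy-N-methylamide of 16
Product: 20 (5R,6E,10S)-12-[(tert-butyldimethylsilyl)oxy]-5-[(2E)-3-iodobut-2-en-1-yl]-4,4,6,10-tetramethyldodeca-1,6-dien-3-one, via magnesium hemiaminal 19 (not isolated)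
Conditions: CH2=CHMgBr, THF, −78 to 0 °C; cold aq. KHSO4
Reagents that add atoms: vinylmagnesium bromide, C=C[Mg]Br
Why: Weinreb ketone synthesis, in which the chelated tetrahedral intermediate stops the addition at the ketone stage and the acidic inverse quench keeps the released amine from adding to the vinyl ketone.

Step 11
Reactants: 20 (5R,6E,10S)-12-[(tert-butyldimethylsilyl)oxy]-5-[(2E)-3-iodobut-2-en-1-yl]-4,4,6,10-tetramethyldodeca-1,6-dien-3-one
Product: 21 the C9–C10 epoxide of 20
Conditions: mCPBA, NaHCO3, CH2Cl2, 0 °C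
Reagents that add atoms: 3-chloroperoxybenzoic acid, OOC(=O)c1cccc(Cl)c1
Why: Prilezhaev epoxidation is selective for the electron-rich trisubstituted C9=C10 alkene over the enone and the alkenyl iodide, it is stereospecific (trans epoxide), and the facial mixture is harmless because C10 later becomes a radical and C9 an alkene carbon.

Step 12
Reactants: 21 the C9–C10 epoxide of 20
Product: 24 (3R,4S)-4-{(4S)-6-[(tert-butyldimethylsilyl)oxy]-1-hydroxy-4-methylhexyl}-3-[(2E)-3-iodobut-2-en-1-yl]-2,2,4-trimethylcyclohexan-1-one, via C10 radical 22 (not isolated), via titanium enolate 23 (not isolated)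
Conditions: Cp2TiCl2 (20 mol%), Mn, 2,4,6-collidine·HCl, THF, rt, slow addition of 21
Reagents that add atoms: none
Why: Reductive epoxide opening with radical conjugate cyclisation (Nugent–RajanBabu reaction in its catalytic variant with a collidinium salt): Cp2TiCl, the trivalent titanium species formed from Cp2TiCl2 and Mn, binds the epoxide oxygen and cleaves the C10–O bond homolytically, so that the tertiary radical 22 forms at C10 while C9 keeps the titanium alkoxide. The closest known reaction type is the titanocene-mediated addition of epoxide-derived radicals to enones and acrylates, and the nucleophilic tertiary radical is polarity-matched with the vinyl ketone. Ring A closes in the 6-endo-trig mode at the unsubstituted terminus C1, because the 5-exo alternative at C2 is anti-Michael and would leave an unstabilised primary radical; the resulting α-keto radical is reduced to titanium enolate 23 and protonated by the collidinium salt, which also turns the catalyst over. C10 is set by the C5 stereocentre in a chair transition state in which the hydrogen on C5 lies next to the bulky C9 branch, the C6 arm points away from the forming bond and the methyl group takes the axial site, so that the methyl lies anti to H5 (the trans ring-fusion relationship of the target). The step needs regioselective opening toward C10, which the trisubstituted epoxide secures, and chemoselectivity for the epoxide over enone and alkenyl iodide, which the low stationary concentration of trivalent titanium should secure; the configuration of the C9 carbinol is of no consequence because step 13 removes it.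

Step 13
Reactants: 24 (3R,4S)-4-{(4S)-6-[(tert-butyldimethylsilyl)oxy]-1-hydroxy-4-methylhexyl}-3-[(2E)-3-iodobut-2-en-1-yl]-2,2,4-trimethylcyclohexan-1-one
Product: 25 (3R,4R)-4-{(1E,4S)-6-[(tert-butyldimethylsilyl)oxy]-4-methylhex-1-en-1-yl}-3-[(2E)-3-iodobut-2-en-1-yl]-2,2,4-trimethylcyclohexan-1-one
Conditions: Burgess reagent, toluene, 70 °C
Reagents that add atoms: none
Why: Burgess dehydration (syn elimination of the sulfamate ester) can take a hydrogen only from C11 because C10 is quaternary, which should give the E C9=C11 alkene and removes the stereochemically undefined carbinol.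

Step 14
Reactants: 25 (3R,4R)-4-{(1E,4S)-6-[(tert-butyldimethylsilyl)oxy]-4-methylhex-1-en-1-yl}-3-[(2E)-3-iodobut-2-en-1-yl]-2,2,4-trimethylcyclohexan-1-one
Product: 27 (5R,9S,10R,13S)-15-[(tert-butyldimethylsilyl)oxy]labd-7-en-3-one, via alkenyl radical 26 (not isolated)
Conditions: Bu3SnH, AIBN, benzene, 80 °C, slow addition
Reagents that add atoms: none
Why: Alkenyl radical cyclisation in which iodine abstraction gives the C8 σ-radical, which closes ring B 6-exo-trig onto C9 through a chair transition state with the C9=C11 unit equatorial, so that C9 carries its side chain equatorial (H9 anti to the C10 methyl group) and the C7=C8 alkene is left in place.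

Step 15
Reactants: 27 (5R,9S,10R,13S)-15-[(tert-butyldimethylsilyl)oxy]labd-7-en-3-one
Product: 28 (5R,9S,10R,13S)-15-hydroxylabd-7-en-3-one
Conditions: HF·pyridine, THF, 0 °C to rt
Reagents that add atoms: none
Why: Fluoride-mediated desilylation frees the primary alcohol without affecting the ketone or the alkene.

Step 16
Reactants: 28 (5R,9S,10R,13S)-15-hydroxylabd-7-en-3-one; 29 (R)-2-methylbutanoic acid
Product: 30 (5R,9S,10R,13S)-3-oxolabd-7-en-15-yl (2R)-2-methylbutanoate
Conditions: EDC·HCl, DMAP (10 mol%), CH2Cl2, 0 °C to rt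
Reagents that add atoms: none
Why: Steglich esterification of the only hydroxyl group, run cold with little DMAP so that the α-stereocentre of the acid is kept.

Step 17
Reactants: 30 (5R,9S,10R,13S)-3-oxolabd-7-en-15-yl (2R)-2-methylbutanoate
Product: 31 (3R,5R,9S,10R,13S)-3-hydroxylabd-7-en-15-yl (2R)-2-methylbutanoate
Conditions: LiBH(s-Bu)3, THF, −78 °C; H2O
Reagents that add atoms: none
Why: Substrate-controlled ketone reduction in which the bulky trialkylborohydride attacks the 4,4-dimethyl-3-ketone from the equatorial direction and so should deliver the axial 3-hydroxyl (trans to the C10 methyl) without touching the ester.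

**Compound list**

1 | (Z)-3-iodobut-2-en-1-ol | C/C(I)=C/CO | starting material
2 | (Z)-1-bromo-3-iodobut-2-ene | C/C(I)=C/CBr | intermediate
3 | (Z)-2-iodohept-2-en-5-yne | C/C(I)=C/CC#CC | intermediate
4 | (S)-citronellol, (3S)-3,7-dimethyloct-6-en-1-ol | OCC[C@@H](C)CCC=C(C)C | starting material
5 | tert-butyl{[(3S)-3,7-dimethyloct-6-en-1-yl]oxy}dimethylsilane | CC(C)(C)[Si](C)(C)OCC[C@@H](C)CCC=C(C)C | intermediate
6 | ozonide (1,2,4-trioxolane) of 5 | CC(C)(C)[Si](C)(C)OCC[C@@H](C)CCC1OOC(C)(C)O1 | intermediate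
7 | (4S)-6-[(tert-butyldimethylsilyl)oxy]-4-methylhexanal | CC(C)(C)[Si](C)(C)OCC[C@@H](C)CCC=O | intermediate
8 | [(2E)-hept-2-en-5-yn-2-yl]lithium | C/C([Li])=C/CC#CC | intermediate
9 | bis[(2Z)-hept-2-en-5-yn-2-yl]zinc | C/C(=C/CC#CC)[Zn]/C(C)=C\CC#CC | intermediate
10 | (3S,6R,7Z)-1-[(tert-butyldimethylsilyl)oxy]-3,7-dimethyldodec-7-en-10-yn-6-ol | CC(C)(C)[Si](C)(C)OCC[C@@H](C)CC[C@@H](O)/C(C)=C\CC#CC | intermediate
11 | chlorozirconocene alkoxide of the (10E)-11-(chlorozirconocenyl) diene derived from 10 | CC(C)(C)[Si](C)(C)OCC[C@@H](C)CC[C@@H](O[Zr](Cl)(C1C=CC=C1)C1C=CC=C1)/C(C)=C\C/C=C(/[Zr](Cl)(C1C=CC=C1)C1C=CC=C1)C | intermediate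
12 | (3S,6R,7Z,10E)-1-[(tert-butyldimethylsilyl)oxy]-11-iodo-3,7-dimethyldodeca-7,10-dien-6-ol | CC(C)(C)[Si](C)(C)OCC[C@@H](C)CC[C@@H](O)/C(C)=C\C/C=C(/I)C | intermediate
13 | 2-methylpropanoate of 12 at the C6 oxygen, (3S,6R,7Z,10E) | CC(C)(C)[Si](C)(C)OCC[C@@H](C)CC[C@@H](OC(=O)C(C)C)/C(C)=C\C/C=C(/I)C | intermediate
14 | trimethylsilyl ketene acetal of 13 | CC(C)(C)[Si](C)(C)OCC[C@@H](C)CC[C@@H](OC(O[Si](C)(C)C)=C(C)C)/C(C)=C\C/C=C(/I)C | intermediate
15 | trimethylsilyl ester of 16 | CC(C)(C)[Si](C)(C)OCC[C@@H](C)CC/C=C(C)/[C@@H](C/C=C(/I)C)C(C)(C)C(=O)O[Si](C)(C)C | intermediate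
16 | (3R,4E,8S)-10-[(tert-butyldimethylsilyl)oxy]-3-[(2E)-3-iodobut-2-en-1-yl]-2,2,4,8-tetramethyldec-4-enoic acid | CC(C)(C)[Si](C)(C)OCC[C@@H](C)CC/C=C(C)/[C@@H](C/C=C(/I)C)C(C)(C)C(O)=O | intermediate
17 | acid chloride of 16 | CC(C)(C)[Si](C)(C)OCC[C@@H](C)CC/C=C(C)/[C@@H](C/C=C(/I)C)C(C)(C)C(Cl)=O | intermediate
18 | N-methoxy-N-methylamide of 16 | CC(C)(C)[Si](C)(C)OCC[C@@H](C)CC/C=C(C)/[C@@H](C/C=C(/I)C)C(C)(C)C(=O)N(C)OC | intermediate
19 | bromomagnesium salt of the tetrahedral vinyl adduct of 18 | CC(C)(C)[Si](C)(C)OCC[C@@H](C)CC/C=C(C)/[C@@H](C/C=C(/I)C)C(C)(C)C(O[Mg]Br)(C=C)N(C)OC | intermediate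
20 | (5R,6E,10S)-12-[(tert-butyldimethylsilyl)oxy]-5-[(2E)-3-iodobut-2-en-1-yl]-4,4,6,10-tetramethyldodeca-1,6-dien-3-one | CC(C)(C)[Si](C)(C)OCC[C@@H](C)CC/C=C(C)/[C@@H](C/C=C(/I)C)C(C)(C)C(=O)C=C | intermediate
21 | 6,7-epoxide of 20 (the C9–C10 epoxide; both trans-epoxide diastereomers; C5 and C13 arranged as in 20) | CC(C)(C)[Si](C)(C)OCC[C@@H](C)CCC1OC1(C)[C@@H](C/C=C(/I)C)C(C)(C)C(=O)C=C | intermediate
22 | tertiary C10 radical from 21 with the C9 oxygen bound to chlorotitanocene | CC(C)(C)[Si](C)(C)OCC[C@@H](C)CCC(O[Ti](Cl)(C1C=CC=C1)C1C=CC=C1)[C](C)[C@@H](C/C=C(/I)C)C(C)(C)C(=O)C=C | intermediate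
23 | ring A titanium enolate (C2=C3–O–Ti) carrying the C9 titanium alkoxide | CC(C)(C)[Si](C)(C)OCC[C@@H](C)CCC(O[Ti](Cl)(C1C=CC=C1)C1C=CC=C1)[C@@]1(C)CC=C(O[Ti](Cl)(C2C=CC=C2)C2C=CC=C2)C(C)(C)[C@@H]1C/C=C(/I)C | intermediate
24 | (3R,4S)-4-{(4S)-6-[(tert-butyldimethylsilyl)oxy]-1-hydroxy-4-methylhexyl}-3-[(2E)-3-iodobut-2-en-1-yl]-2,2,4-trimethylcyclohexan-1-one (both carbinol epimers; ring methyl on C4 trans to H3) | CC(C)(C)[Si](C)(C)OCC[C@@H](C)CCC(O)[C@@]1(C)CCC(=O)C(C)(C)[C@@H]1C/C=C(/I)C | intermediate
25 | (3R,4R)-4-{(1E,4S)-6-[(tert-butyldimethylsilyl)oxy]-4-methylhex-1-en-1-yl}-3-[(2E)-3-iodobut-2-en-1-yl]-2,2,4-trimethylcyclohexan-1-one | CC(C)(C)[Si](C)(C)OCC[C@@H](C)C/C=C/[C@@]1(C)CCC(=O)C(C)(C)[C@@H]1C/C=C(/I)C | intermediate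
26 | C8 alkenyl radical formed from 25 by loss of iodine | CC(C)(C)[Si](C)(C)OCC[C@@H](C)C/C=C/[C@@]1(C)CCC(=O)C(C)(C)[C@@H]1CC=[C]C | intermediate
27 | (5R,9S,10R,13S)-15-[(tert-butyldimethylsilyl)oxy]labd-7-en-3-one | CC(C)(C)[Si](C)(C)OCC[C@@H](C)CC[C@H]1C(C)=CC[C@H]2C(C)(C)C(=O)CC[C@]12C | intermediate
28 | (5R,9S,10R,13S)-15-hydroxylabd-7-en-3-one | OCC[C@@H](C)CC[C@H]1C(C)=CC[C@H]2C(C)(C)C(=O)CC[C@]12C | intermediate
29 | (R)-2-methylbutanoic acid | CC[C@@H](C)C(O)=O | starting material
30 | (5R,9S,10R,13S)-3-oxolabd-7-en-15-yl (2R)-2-methylbutanoate | CC[C@@H](C)C(=O)OCC[C@@H](C)CC[C@H]1C(C)=CC[C@H]2C(C)(C)C(=O)CC[C@]12C | intermediate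
31 | (3R,5R,9S,10R,13S)-3-hydroxylabd-7-en-15-yl (2R)-2-methylbutanoate (3-hydroxyl axial) | CC[C@@H](C)C(=O)OCC[C@@H](C)CC[C@H]1C(C)=CC[C@H]2C(C)(C)[C@H](O)CC[C@]12C | target

**Totals.** 17 steps. Longest linear sequence: 15 steps (steps 3–17 from 4; equally steps 1, 2 and 5–17 from 1).

**Steps most likely to fail**

1. Step 12. The tertiary radical may be intercepted by trivalent titanium (loss of a hydrogen to give an exocyclic allylic alcohol, or reduction) before it reaches C1. The enone may also be reduced or oligomerised by the low-valent metal, and the facial selectivity at C10 may be incomplete. The fallback avoids titanium and sets out from vinyl ketone 20. A Schenck ene reaction with singlet oxygen (O2, tetraphenylporphyrin, visible light, CH2Cl2) should take a hydrogen from the C20 methyl, which is geminal to the bulky C5 branch, and give the allylic hydroperoxide F1. PPh3 reduces it to the allylic alcohol F2 (C10=CH2, C9–OH). Hydrogen-atom transfer from an iron hydride (Fe(acac)3 30 mol%, PhSiH3, EtOH, 60 °C; reductive olefin–enone coupling) then creates the same tertiary C10 radical from the 1,1-disubstituted alkene and closes ring A. The route is rejoined at hydroxy ketone 24.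

2. Step 14. The alkenyl radical may be reduced by the stannane before it cyclises, and the facial selectivity at C9 may be insufficient.

3. Step 13. The hindered sulfamate next to the quaternary C10 may ionise and suffer a 1,2-shift instead of syn elimination. In the fallback the C9=C11 alkene is introduced before ring A is closed. The allylic alcohol F2 (from 20 via the allylic hydroperoxide F1, as above) should lose water easily with the Burgess reagent, because elimination now gives the conjugated diene F3. Hydrogen-atom transfer to the terminal CH2 of this diene (Fe(acac)3 30 mol%, PhSiH3, EtOH, 60 °C) gives an allyl radical that cyclises through its tertiary C10 terminus onto the vinyl ketone. The route is rejoined at alkene 25.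

Further compounds
F1 | step 12 | allylic hydroperoxide from 20 (C10=CH2, C9–OOH; both C9 epimers) | CC(C)(C)[Si](C)(C)OCC[C@@H](C)CCC(OO)C(=C)[C@@H](C/C=C(/I)C)C(C)(C)C(=O)C=C
F2 | step 12 | allylic alcohol from F1 (C10=CH2, C9–OH; both C9 epimers) | CC(C)(C)[Si](C)(C)OCC[C@@H](C)CCC(O)C(=C)[C@@H](C/C=C(/I)C)C(C)(C)C(=O)C=C
F3 | step 13 | conjugated diene from F2 (C20=C10–C9=C11, E) | CC(C)(C)[Si](C)(C)OCC[C@@H](C)C/C=C/C(=C)[C@@H](C/C=C(/I)C)C(C)(C)C(=O)C=C
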